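## Retrosynthetic overview

- The 1,2-dioxane is the ring–chain tautomer of a γ-hydroperoxy β-keto ester, so the C3 hemiketal closes last and takes the thermodynamic (anomeric) configuration.
- Key disconnection C5–C6: a ketone homoenolate equivalent (a cyclopropyl silyl ether carrying C1–C5 and the C4 stereocentre) adds to a tertiary peroxycarbenium ion made from a methyl ketone peroxyketal. This forms the C–C bond and the tertiary C–OO centre in one step.
- The methyl ketone comes from a Cu-catalysed asymmetric conjugate addition of a (Z)-styrenyl alkyl Grignard reagent to (E)-pent-3-en-2-one (sets the side-chain methyl centre). The Grignard comes from phenylacetylene, 1,6-dibromohexane and a Lindlar reduction.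
- The homoenolate comes from the Roche-ester bromide via 2-methylcyclopropanone and a Reformatsky addition (C4 from the chiral pool).
- Ring order: sacrificial cyclopropane first (opened in the key step), 1,2-dioxane last.

Assumption: in the two catalyst-controlled steps (3 and 8) the catalyst antipode that gives the drawn configuration is used; the sense is assigned by analogy and must be confirmed on the first run.

## Route

Step 1
Reactants: 1 phenylacetylene; 2 1,6-dibromohexane
Product: 4 (8-bromooct-1-yn-1-yl)benzene, via lithium phenylacetylide 3 (not isolated)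
Conditions: n-BuLi, THF, −78 °C; then 2 (4 equiv), DMPU, −78 °C → rt; excess 2 distilled off
Reagents that add atoms: none
Why: SN2 alkylation of a lithium acetylide by a primary bromide, with excess dibromide suppressing double alkylation.

Step 2
Reactants: 4 (8-bromooct-1-yn-1-yl)benzene
Product: 5 [(1Z)-8-bromooct-1-en-1-yl]benzene
Conditions: H2 (1 atm), Lindlar catalyst, quinoline, EtOAc, rt
Reagents that add atoms: none
Why: Lindlar semihydrogenation delivers H2 syn on the poisoned Pd surface, which sets the Z alkene and leaves the primary bromide untouched.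

Step 3
Reactants: 5 [(1Z)-8-bromooct-1-en-1-yl]benzene; 6 (3E)-pent-3-en-2-one
Product: 8 (4R,11Z)-4-methyl-12-phenyldodec-11-en-2-one, via Grignard reagent 7 (not isolated)
Conditions: Mg, Et2O, rt; then CuBr·SMe2 (5 mol %), Josiphos-type ligand (6 mol %, antipode giving 4R), slow addition of 6, t-BuOMe, −75 °C; NH4Cl aq
Reagents that add atoms: none
Why: Copper/ferrocenyl-diphosphine-catalysed asymmetric conjugate addition of a Grignard reagent to an acyclic enone, in which the catalyst sets C4 (R), the future side-chain methyl centre.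

Step 4
Reactants: 8 (4R,11Z)-4-methyl-12-phenyldodec-11-en-2-one
Product: 10 (2RS,4R,11Z)-2-hydroperoxy-2-methoxy-4-methyl-12-phenyldodec-11-ene, via dimethyl ketal 9 (not isolated)
Conditions: HC(OMe)3 (neat), PPTS (cat.), rt; concentrate; then anhydrous H2O2 in Et2O (1.5 equiv), PPTS (cat.), 0 °C
Reagents that add atoms: trimethyl orthoformate COC(OC)OC; hydrogen peroxide OO
Why: Ketalisation followed by acid-catalysed perhydrolysis (exchange of one methoxy group for OOH via the oxocarbenium ion); C2 forms as a mixture, which does not matter because it becomes planar in step 8.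

Step 5
Reactants: 10 (2RS,4R,11Z)-2-hydroperoxy-2-methoxy-4-methyl-12-phenyldodec-11-ene
Product: 11 triethyl{[(2RS,4R,11Z)-2-methoxy-4-methyl-12-phenyldodec-11-en-2-yl]peroxy}silane
Conditions: TESCl, imidazole, DMF, 0 °C
Reagents that add atoms: chlorotriethylsilane CC[Si](Cl)(CC)CC
Why: O-silylation of the hydroperoxide gives a silyl peroxyketal that survives Lewis acids and leaves methoxide as the only ionisable group.

Step 6
Reactants: 12 methyl (2S)-3-bromo-2-methylpropanoate
Product: 14 (2R)-1-methoxy-2-methylcyclopropan-1-ol (C1 epimers), via silyl methyl ketal 13 (not isolated)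
Conditions: Na dispersion, TMSCl, Et2O, reflux; filter, concentrate; then MeOH, rt
Reagents that add atoms: none
Why: Rühlmann-type reductive 1,3-cyclisation of a β-halo ester under silyl trapping, then methanolysis of the O–Si bond; C2 comes from the Roche-ester chiral pool and is not touched (S→R is a CIP priority change only).

Step 7
Reactants: 14 (2R)-1-methoxy-2-methylcyclopropan-1-ol
Product: 17 methyl 2-[(2R)-2-methyl-1-(trimethylsilyloxy)cyclopropyl]acetate (C1 epimers), via (2R)-2-methylcyclopropanone 15 (not isolated), via zinc cyclopropanolate 16 (not isolated)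
Conditions: MeMgBr (1.0 equiv), THF, 0 °C; then BrZnCH2CO2Me (from methyl bromoacetate and Zn dust, THF), 0 °C → rt; then TMSCl, DMAP (cat.), 0 °C
Reagents that add atoms: methyl bromoacetate COC(=O)CBr; chlorotrimethylsilane C[Si](C)(C)Cl
Why: The magnesium hemiketalate releases the cyclopropanone, which takes up the Reformatsky reagent (the known hemiketal/Grignard chemistry extended to a zinc enolate) and is silylated in situ; C2 is not enolisable in the cyclopropanone and keeps its configuration.

Step 8
Reactants: 11 triethyl{[(2RS,4R,11Z)-2-methoxy-4-methyl-12-phenyldodec-11-en-2-yl]peroxy}silane; 17 methyl 2-[(2R)-2-methyl-1-(trimethylsilyloxy)cyclopropyl]acetate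
Product: 18 methyl (4R,6S,8R,15Z)-4,6,8-trimethyl-3-oxo-16-phenyl-6-[(triethylsilyl)peroxy]hexadec-15-enoate
Conditions: confined chiral imidodiphosphorimidate (IDPi) acid (3 mol %, antipode giving 6S), 17 (1.5 equiv), toluene/CH2Cl2, −78 °C; Et3N, then NaHCO3 aq
Reagents that add atoms: none
Why: Proposed new method: the silylated IDPi (a silylium-type Lewis acid formed from the acid and 17) removes the methoxy group of 11 to give a tertiary peroxycarbenium ion paired with the confined chiral anion; the strained C1–C3 σ-bond of the siloxycyclopropane, acting as a ketone homoenolate, attacks this cation through its CH2 corner, the ring opens to the silylated β-keto ester and the silyl group passes to the next molecule of 11 (a homo-Mukaiyama addition); the anion, not the substrate, must distinguish CH3 from CH2R on the cation and is relied on for 6S, while C4 (cyclopropane C2) is untouched; the closest known reaction types are Lewis-acid additions of allylsilanes and silyl ketene acetals to ketone-derived peroxycarbenium ions, ring-opening additions of cyclopropyl silyl ethers to oxocarbenium ions, and IDPi-catalysed asymmetric additions of silyl nucleophiles to aliphatic oxocarbenium ions and to silyl-activated methyl alkyl ketones.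

Step 9
Reactants: 18 methyl (4R,6S,8R,15Z)-4,6,8-trimethyl-3-oxo-16-phenyl-6-[(triethylsilyl)peroxy]hexadec-15-enoate
Product: 20 methyl 2-{(3S,4R,6S)-3-hydroxy-4,6-dimethyl-6-[(2R,9Z)-2-methyl-10-phenyldec-9-en-1-yl]-1,2-dioxan-3-yl}acetate, via open-chain hydroperoxide 19 (not isolated)
Conditions: TBAF, AcOH (1:1), THF, 0 °C; then SiO2 chromatography
Reagents that add atoms: none
Why: Fluoride desilylation frees the tertiary hydroperoxide, which closes onto the C3 ketone (6-exo hemiketalisation, ring–chain tautomerism) and equilibrates to the anomer with axial OH and equatorial CH2CO2Me, C4-methyl and C6 side chain, which is 3S for 4R,6S; any 6R epimer is a 4,6-trans dioxane and is removed on the column.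

## Compound list

1 | phenylacetylene | C#Cc1ccccc1 | starting material
2 | 1,6-dibromohexane | BrCCCCCCBr | starting material
3 | lithium phenylacetylide | [Li]C#Cc1ccccc1 | intermediate
4 | (8-bromooct-1-yn-1-yl)benzene | BrCCCCCCC#Cc1ccccc1 | intermediate
5 | [(1Z)-8-bromooct-1-en-1-yl]benzene | BrCCCCCC/C=C\c1ccccc1 | intermediate
6 | (3E)-pent-3-en-2-one | C/C=C/C(C)=O | starting material
7 | [(7Z)-8-phenyloct-7-en-1-yl]magnesium bromide | Br[Mg]CCCCCC/C=C\c1ccccc1 | intermediate
8 | (4R,11Z)-4-methyl-12-phenyldodec-11-en-2-one | CC(=O)C[C@H](C)CCCCCC/C=C\c1ccccc1 | intermediate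
9 | (4R,11Z)-2,2-dimethoxy-4-methyl-12-phenyldodec-11-ene | COC(C)(OC)C[C@H](C)CCCCCC/C=C\c1ccccc1 | intermediate
10 | (2RS,4R,11Z)-2-hydroperoxy-2-methoxy-4-methyl-12-phenyldodec-11-ene | COC(C)(OO)C[C@H](C)CCCCCC/C=C\c1ccccc1 | intermediate
11 | triethyl{[(2RS,4R,11Z)-2-methoxy-4-methyl-12-phenyldodec-11-en-2-yl]peroxy}silane | CC[Si](CC)(CC)OOC(C)(OC)C[C@H](C)CCCCCC/C=C\c1ccccc1 | intermediate
12 | methyl (2S)-3-bromo-2-methylpropanoate | COC(=O)[C@H](C)CBr | starting material
13 | trimethyl{[(2R)-1-methoxy-2-methylcyclopropyl]oxy}silane (C1 epimers) | COC1(O[Si](C)(C)C)C[C@H]1C | intermediate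
14 | (2R)-1-methoxy-2-methylcyclopropan-1-ol (C1 epimers) | COC1(O)C[C@H]1C | intermediate
15 | (2R)-2-methylcyclopropan-1-one | O=C1C[C@H]1C | intermediate
16 | bromozinc (2R)-1-(2-methoxy-2-oxoethyl)-2-methylcyclopropan-1-olate (C1 epimers) | COC(=O)CC1(O[Zn]Br)C[C@H]1C | intermediate
17 | methyl 2-[(2R)-2-methyl-1-(trimethylsilyloxy)cyclopropyl]acetate (C1 epimers) | COC(=O)CC1(O[Si](C)(C)C)C[C@H]1C | intermediate
18 | methyl (4R,6S,8R,15Z)-4,6,8-trimethyl-3-oxo-16-phenyl-6-[(triethylsilyl)peroxy]hexadec-15-enoate | COC(=O)CC(=O)[C@H](C)C[C@@](C)(OO[Si](CC)(CC)CC)C[C@H](C)CCCCCC/C=C\c1ccccc1 | intermediate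
19 | methyl (4R,6S,8R,15Z)-6-hydroperoxy-4,6,8-trimethyl-3-oxo-16-phenylhexadec-15-enoate | COC(=O)CC(=O)[C@H](C)C[C@@](C)(OO)C[C@H](C)CCCCCC/C=C\c1ccccc1 | intermediate
20 | methyl 2-{(3S,4R,6S)-3-hydroxy-4,6-dimethyl-6-[(2R,9Z)-2-methyl-10-phenyldec-9-en-1-yl]-1,2-dioxan-3-yl}acetate | COC(=O)C[C@]1(O)OO[C@@](C)(C[C@H](C)CCCCCC/C=C\c2ccccc2)C[C@H]1C | target

## Step count and risks

Total step count: 9. Longest linear sequence: 7 (steps 1, 2, 3, 4, 5, 8, 9); steps 6 and 7 form the convergent branch.

Stereocentres: the side-chain methyl centre is set in step 3, C4 comes from 12, C6 is set in step 8, and C3 is set thermodynamically in step 9. C4 sits at the γ-position of the β-keto ester and is not expected to epimerise under the buffered conditions used.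

The three steps most likely to fail:

Step 8 (most likely). The siloxycyclopropane may be too weak a nucleophile for the hindered cation, the cation may lose a proton instead, and the catalyst may not differentiate CH3 from CH2R. The fallback sets out from 11 and 13 and comes back to the route at 18. Compound 13 is distilled instead of being methanolysed and used as an ester homoenolate: with TMSOTf (or TiCl4, through the trichlorotitanium homoenolate) in CH2Cl2 at −78 °C it adds to the peroxycarbenium ion from 11 and gives methyl (2R,4RS,6R,13Z)-2,4,6-trimethyl-14-phenyl-4-[(triethylsilyl)peroxy]tetradec-13-enoate F1. MeNHOMe·HCl/i-PrMgCl (THF, −20 °C) converts this into (2R,4RS,6R,13Z)-N-methoxy-N,2,4,6-tetramethyl-14-phenyl-4-[(triethylsilyl)peroxy]tetradec-13-enamide F2, and the lithium enolate of methyl acetate (THF, −78 °C) then gives 18 as a mixture of C6 epimers. Without catalyst control, the 4,6-cis (target) and 4,6-trans dioxanes are separated after step 9, at best half of the material being the target.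

Step 7. Release of the cyclopropanone may be slow at a temperature the zinc enolate tolerates, Favorskii-type opening may compete, and the in-situ silylation may be incomplete. The fallback sets out from 14 and comes back at 18. Allylmagnesium bromide (2.2 equiv, THF, 0 °C → rt) adds to the released cyclopropanone to give (2R)-2-methyl-1-(prop-2-en-1-yl)cyclopropan-1-ol F3. TBSOTf/2,6-lutidine gives tert-butyldimethyl{[(2R)-2-methyl-1-(prop-2-en-1-yl)cyclopropyl]oxy}silane F4. Ozonolysis in methanolic NaOH (CH2Cl2, −78 °C) turns the terminal alkene directly into methyl 2-[(2R)-1-{[tert-butyl(dimethyl)silyl]oxy}-2-methylcyclopropyl]acetate F5, the TBS analogue of 17, which replaces 17 in step 8 and gives 18.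

Step 4. Perhydrolysis may run on to the gem-dihydroperoxide or fall back to the ketone. The fallback sets out from 8 and comes back at 18. Ketone 8 with ethereal H2O2 and catalytic phosphomolybdic acid gives (4R,11Z)-2,2-dihydroperoxy-4-methyl-12-phenyldodec-11-ene F6. TESCl/imidazole gives (4R,11Z)-4-methyl-12-phenyl-2,2-bis[(triethylsilyl)peroxy]dodec-11-ene F7, which replaces 11 in step 8: the silyl Lewis acid removes one silylperoxy group to give the same peroxycarbenium ion and hence 18.

Further compounds
F1 | step 8 | methyl (2R,4RS,6R,13Z)-2,4,6-trimethyl-14-phenyl-4-[(triethylsilyl)peroxy]tetradec-13-enoate | COC(=O)[C@H](C)CC(C)(OO[Si](CC)(CC)CC)C[C@H](C)CCCCCC/C=C\c1ccccc1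
F2 | step 8 | (2R,4RS,6R,13Z)-N-methoxy-N,2,4,6-tetramethyl-14-phenyl-4-[(triethylsilyl)peroxy]tetradec-13-enamide | CON(C)C(=O)[C@H](C)CC(C)(OO[Si](CC)(CC)CC)C[C@H](C)CCCCCC/C=C\c1ccccc1
F3 | step 7 | (2R)-2-methyl-1-(prop-2-en-1-yl)cyclopropan-1-ol | C=CCC1(O)C[C@H]1C
F4 | step 7 | tert-butyldimethyl{[(2R)-2-methyl-1-(prop-2-en-1-yl)cyclopropyl]oxy}silane | C=CCC1(O[Si](C)(C)C(C)(C)C)C[C@H]1C
F5 | step 7 | methyl 2-[(2R)-1-{[tert-butyl(dimethyl)silyl]oxy}-2-methylcyclopropyl]acetate | COC(=O)CC1(O[Si](C)(C)C(C)(C)C)C[C@H]1C
F6 | step 4 | (4R,11Z)-2,2-dihydroperoxy-4-methyl-12-phenyldodec-11-ene | CC(OO)(OO)C[C@H](C)CCCCCC/C=C\c1ccccc1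
F7 | step 4 | (4R,11Z)-4-methyl-12-phenyl-2,2-bis[(triethylsilyl)peroxy]dodec-11-ene | CC(OO[Si](CC)(CC)CC)(OO[Si](CC)(CC)CC)C[C@H](C)CCCCCC/C=C\c1ccccc1
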